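**Strategy.** The tetrahydrochromone half is disconnected at O1–C2 and C5–O. In its carbocyclic ring, C8a is the carbonyl carbon, C4a the α-carbon and C5 the β-carbon of a cyclohex-2-enone that carries the C4 ynone on C4a. One hydrative cascade therefore installs the C5 hydroxyl and closes the γ-pyranone ring: water adds to C5 and the C8a enol oxygen closes on alkyne carbon C2. The precursor is a D-glucose-derived 2-alkynoyl cyclohexenone with two methoxymethyl ethers (future O6, O7) and the chromone aryl ether (future C8) set by Mitsunobu inversion. It is released by a neutral oxidation directly before use. Acid then frees the 6,7-diol.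

Key step: step 16

Remark: PMB = 4-methoxybenzyl, MOM = methoxymethyl, ArO = [7-methoxy-4-oxo-2-(2-phenylethyl)-4H-chromen-6-yl]oxy; carbocycles are numbered as cyclohexenones (C1 = C=O), bicycles as chromones; the carbinol carbons made in steps 6 and 14 are assumed to form as epimer mixtures and are carried on unseparated because both are oxidised later.

Step 1
Reactants: 1 methyl 4,6-O-[(R)-benzylidene]-α-D-glucopyranoside
Product: 3 methyl 4,6-O-benzylidene-2-O-PMB-α-D-glucopyranoside, via 2,3-O-dibutylstannylene acetal 2 (not isolated)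
Conditions: Bu2SnO, MeOH, 65 °C; evaporate; PMBCl, Bu4NI, toluene, 100 °C
Reagents that add atoms: 4-methoxybenzyl chloride, COc1ccc(CCl)cc1; dibutyltin oxide, CCCC[Sn](=O)CCCC (its atoms stay only in 2)
Why: Stannylene-mediated regioselective O-alkylation, in which O2, activated by the cis anomeric methoxy group, is the more nucleophilic tin-bound oxygen of an α-glucoside and should take the PMB group while O3–H stays free.

Step 2
Reactants: 3 methyl 4,6-O-benzylidene-2-O-PMB-α-D-glucopyranoside
Product: 4 methyl 2-O-PMB-α-D-glucopyranoside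
Conditions: camphorsulfonic acid (cat.), MeOH, 23 °C; Et3N
Reagents that add atoms: none
Why: Acid-catalysed transacetalisation in methanol removes the benzylidene acetal, while the PMB ether and the methyl glycoside are stable to catalytic sulfonic acid at room temperature.

Step 3
Reactants: 4 methyl 2-O-PMB-α-D-glucopyranoside
Product: 5 methyl 6-deoxy-6-iodo-2-O-PMB-α-D-glucopyranoside
Conditions: I2, PPh3, imidazole, THF, 0 → 50 °C
Reagents that add atoms: iodine, II
Why: Garegg–Samuelsson (Appel-type) iodination proceeds through an alkoxyphosphonium ion that forms and is displaced fastest at the unhindered primary C6, so the secondary 3- and 4-hydroxyls should remain.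

Step 4
Reactants: 5 methyl 6-deoxy-6-iodo-2-O-PMB-α-D-glucopyranoside
Product: 6 methyl 6-deoxy-6-iodo-3,4-bis-O-MOM-2-O-PMB-α-D-glucopyranoside
Conditions: MOMCl, i-Pr2NEt, Bu4NI (cat.), CH2Cl2, 0 → 40 °C
Reagents that add atoms: chloromethyl methyl ether, COCCl
Why: Williamson-type alkylation of both secondary hydroxyls by the highly reactive α-chloro ether under a hindered amine base, which is too weak to trigger 3,6-anhydro ring formation from the primary iodide.

Step 5
Reactants: 6 methyl 6-deoxy-6-iodo-3,4-bis-O-MOM-2-O-PMB-α-D-glucopyranoside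
Product: 7 (2R,3S,4R)-3,4-bis(methoxymethoxy)-2-[(4-methoxybenzyl)oxy]hex-5-enal
Conditions: Zn dust (activated), THF/H2O 9:1, ultrasound, 40 °C
Reagents that add atoms: none
Why: Bernet–Vasella reductive fragmentation, in which zinc inserts into C6–I and the organozinc expels the ring oxygen from C5, giving the C5=C6 alkene and, after loss of methoxide from C1, the aldehyde with C2–C4 untouched.

Step 6
Reactants: 7 (2R,3S,4R)-3,4-bis(methoxymethoxy)-2-[(4-methoxybenzyl)oxy]hex-5-enal
Product: 8 (4S,5S,6R)-5,6-bis(methoxymethoxy)-4-[(4-methoxybenzyl)oxy]octa-1,7-dien-3-ol (both C3 epimers)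
Conditions: CH2=CHMgBr, THF, −78 → 0 °C; aq NH4Cl
Reagents that add atoms: vinylmagnesium bromide, C=C[Mg]Br
Why: Grignard 1,2-addition to the aldehyde, where the new carbinol centre need not be controlled because this carbon becomes the ring ketone in step 8.

Step 7
Reactants: 8 (4S,5S,6R)-5,6-bis(methoxymethoxy)-4-[(4-methoxybenzyl)oxy]octa-1,7-dien-3-ol
Product: 9 (4R,5S,6S)-4,5-bis(methoxymethoxy)-6-[(4-methoxybenzyl)oxy]cyclohex-2-en-1-ol (both C1 epimers)
Conditions: second-generation Grubbs catalyst (3 mol %), CH2Cl2 (0.01 M), 40 °C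
Reagents that add atoms: none
Why: Ring-closing olefin metathesis of a 1,7-diene to a cyclohexene with loss of ethene, a reliable closure for polyoxygenated sugar-derived dienes that should work for both carbinol epimers.

Step 8
Reactants: 9 (4R,5S,6S)-4,5-bis(methoxymethoxy)-6-[(4-methoxybenzyl)oxy]cyclohex-2-en-1-ol
Product: 10 (4R,5S,6R)-4,5-bis(methoxymethoxy)-6-[(4-methoxybenzyl)oxy]cyclohex-2-en-1-one
Conditions: Dess–Martin periodinane, CH2Cl2, 0 → 23 °C
Reagents that add atoms: none
Why: Dess–Martin oxidation of the allylic alcohol under near-neutral conditions should converge both epimers to one enone without touching the acetals or the PMB ether and without epimerising C6.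

Step 9
Reactants: 10 (4R,5S,6R)-4,5-bis(methoxymethoxy)-6-[(4-methoxybenzyl)oxy]cyclohex-2-en-1-one
Product: 11 (4R,5S,6R)-2-iodo-4,5-bis(methoxymethoxy)-6-[(4-methoxybenzyl)oxy]cyclohex-2-en-1-one
Conditions: I2, pyridine, CH2Cl2, 0 → 23 °C
Reagents that add atoms: iodine, II
Why: Johnson α-iodination of an enone (pyridine conjugate addition, iodination of the enolate, loss of pyridine) places iodine on C2, the future C4a, and is run before the aryl ether is installed so that this centre never meets the amine.

Step 10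
Reactants: 11 (4R,5S,6R)-2-iodo-4,5-bis(methoxymethoxy)-6-[(4-methoxybenzyl)oxy]cyclohex-2-en-1-one
Product: 12 (4R,5R,6R)-6-hydroxy-2-iodo-4,5-bis(methoxymethoxy)cyclohex-2-en-1-one
Conditions: DDQ, CH2Cl2/pH 7 buffer 10:1, 0 → 23 °C
Reagents that add atoms: none
Why: Oxidative cleavage of the electron-rich PMB ether by DDQ through its benzylic oxocarbenium ion frees only the C6 hydroxyl, the MOM ethers and the iodoenone being inert to the quinone.

Step 11
Reactants: 13 1-(2,5-dihydroxy-4-methoxyphenyl)ethanone; 14 ethyl 3-phenylpropanoate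
Product: 16 6-hydroxy-7-methoxy-2-(2-phenylethyl)-4H-chromen-4-one, via 1,3-diketone 15 (not isolated)
Conditions: NaH (5 equiv), THF, 65 °C, N2; then AcOH, conc. HCl, 90 °C
Reagents that add atoms: none
Why: Crossed Claisen condensation of the acetophenone enolate (both phenols first converted to phenoxides) with the ester gives the 1,3-diketone, and acid-catalysed cyclodehydration through the ortho hydroxyl closes the chromone, the standard construction of 2-(2-phenylethyl)chromones.

Step 12
Reactants: 12 (4R,5R,6R)-6-hydroxy-2-iodo-4,5-bis(methoxymethoxy)cyclohex-2-en-1-one; 16 6-hydroxy-7-methoxy-2-(2-phenylethyl)-4H-chromen-4-one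
Product: 17 (4R,5S,6S)-6-ArO-2-iodo-4,5-bis(methoxymethoxy)cyclohex-2-en-1-one
Conditions: PPh3, DIAD, THF, 0 → 23 °C
Reagents that add atoms: none
Why: Mitsunobu etherification, in which the phenol (pKa about 10) protonates the betaine and its anion displaces the oxyphosphonium group by an SN2 process accelerated by the adjacent carbonyl, so C6 is inverted and the aryloxy group ends cis to the C5 MOM ether (future C8/C7).

Step 13
Reactants: 18 4-phenyl-1-butyne
Product: 20 5-phenylpent-2-ynal, via lithium acetylide 19 (not isolated)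
Conditions: n-BuLi, THF, −78 °C; DMF, −78 → 0 °C; pour into 10% aq KH2PO4/MTBE, 0 °C
Reagents that add atoms: N,N-dimethylformamide, CN(C)C=O; n-butyllithium, [Li]CCCC (lithium stays only in 19)
Why: Deprotonation of the terminal alkyne and formylation of the lithium acetylide with DMF, with a buffered reverse quench so that the liberated dimethylamine cannot add to the ynal.

Step 14
Reactants: 17 (4R,5S,6S)-6-ArO-2-iodo-4,5-bis(methoxymethoxy)cyclohex-2-en-1-one; 20 5-phenylpent-2-ynal
Product: 21 (4R,5S,6S)-6-ArO-2-(1-hydroxy-5-phenylpent-2-yn-1-yl)-4,5-bis(methoxymethoxy)cyclohex-2-en-1-one (both carbinol epimers)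
Conditions: CrCl2 (4 equiv), NiCl2 (1 mol %), DMF, 23 °C
Reagents that add atoms: none
Why: Nozaki–Hiyama–Kishi coupling, in which nickel-catalysed insertion into the alkenyl C–I bond and transmetallation give an alkenylchromium species that adds to the aldehyde while ignoring the ketone, the pyranone and the acetals; the carbinol configuration is irrelevant because step 15 removes it.

Step 15
Reactants: 21 (4R,5S,6S)-6-ArO-2-(1-hydroxy-5-phenylpent-2-yn-1-yl)-4,5-bis(methoxymethoxy)cyclohex-2-en-1-one
Product: 22 (4R,5S,6S)-6-ArO-4,5-bis(methoxymethoxy)-2-(5-phenylpent-2-ynoyl)cyclohex-2-en-1-one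
Conditions: Dess–Martin periodinane, CH2Cl2, 0 °C; filter, use at once
Reagents that add atoms: none
Why: Dess–Martin oxidation of the allylic and propargylic carbinol releases the strongly electrophilic alkylidene 1,3-dicarbonyl under base-free conditions, so C6–H is not epimerised and the C5 MOM ether is not lost by β-elimination.

Step 16
Reactants: 22 (4R,5S,6S)-6-ArO-4,5-bis(methoxymethoxy)-2-(5-phenylpent-2-ynoyl)cyclohex-2-en-1-one
Product: 24 (5S,6R,7S,8S)-8-ArO-5-hydroxy-6,7-bis(methoxymethoxy)-2-(2-phenylethyl)-5,6,7,8-tetrahydro-4H-chromen-4-one, via enolised C5 hydrate 23 (not isolated)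
Conditions: AuCl3 (5 mol %), H2O (10 equiv), MeCN, 0 → 23 °C
Reagents that add atoms: water, O
Why: Proposed new method: C5 of 22 is the terminus of an alkylidene 1,3-dicarbonyl, so water should add there reversibly (oxa-Michael) to give the enolised diketone 23, whose ring enol oxygen on C8a then attacks the gold-activated ynone at its β-carbon C2, and protodeauration with tautomerisation to the aromatic 4-pyranone makes the sequence irreversible. The closest known reactions are the AuCl3-catalysed nucleophile-triggered cyclisation of 2-(1-alkynyl)-2-alken-1-ones to furans and the acid- or gold-catalysed cyclisation of enolised hydroxy ynones to 4-pyranones, which are merged here on a 2-alkynoyl enone. The pyranone ring closes 6-endo-dig, favoured over 5-exo-dig attack at C3 by the Michael polarisation of the ynone and by the aromaticity of the product. The new C5 stereocentre is set by approach of water anti to the adjacent C6 MOM ether, and because the C5–O bond can ionise to an O1-stabilised cation under the weakly acidic conditions the 5,6-trans carbinol should also be the equilibrium product. The site selectivity required, water at alkene carbon C5 and not at alkyne carbon C2, rests on the double carbonyl activation of C5 against the single activation of C2, and both hydration at C5 and a closure through the C5 hydroxyl (a non-aromatic dihydropyranone) remain reversible until the aromatic ring forms. Gold catalysis is preferred to base because C8–H, α to the C8a carbonyl with the C7 MOM ether β to it, would otherwise risk epimerisation and elimination toward an aromatic chromone.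

Step 17
Reactants: 24 (5S,6R,7S,8S)-8-ArO-5-hydroxy-6,7-bis(methoxymethoxy)-2-(2-phenylethyl)-5,6,7,8-tetrahydro-4H-chromen-4-one
Product: 25 (5S,6R,7S,8S)-8-ArO-5,6,7-trihydroxy-2-(2-phenylethyl)-5,6,7,8-tetrahydro-4H-chromen-4-one (CNP0125425.2)
Conditions: 3 M aq HCl, THF, 40 °C
Reagents that add atoms: none
Why: Acid hydrolysis of the two formaldehyde acetals with water as the only nucleophile, so that any reversible ionisation at C5 can only return the carbinol, while the C8 aryl ether, whose cation has no O1 stabilisation, should not be cleaved.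

**Compound list**

1 | methyl 4,6-O-[(R)-benzylidene]-α-D-glucopyranoside | CO[C@H]1O[C@@H]2CO[C@@H](c3ccccc3)O[C@H]2[C@H](O)[C@H]1O | starting material
2 | methyl 4,6-O-benzylidene-2,3-O-(dibutylstannylene)-α-D-glucopyranoside | CO[C@H]1O[C@@H]2CO[C@@H](c3ccccc3)O[C@H]2[C@@H]2O[Sn](CCCC)(CCCC)O[C@@H]12 | intermediate (not isolated)
3 | methyl 4,6-O-benzylidene-2-O-(4-methoxybenzyl)-α-D-glucopyranoside | CO[C@H]1O[C@@H]2CO[C@@H](c3ccccc3)O[C@H]2[C@H](O)[C@H]1OCc1ccc(OC)cc1 | intermediate
4 | methyl 2-O-(4-methoxybenzyl)-α-D-glucopyranoside | CO[C@H]1O[C@H](CO)[C@@H](O)[C@H](O)[C@H]1OCc1ccc(OC)cc1 | intermediate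
5 | methyl 6-deoxy-6-iodo-2-O-(4-methoxybenzyl)-α-D-glucopyranoside | CO[C@H]1O[C@H](CI)[C@@H](O)[C@H](O)[C@H]1OCc1ccc(OC)cc1 | intermediate
6 | methyl 6-deoxy-6-iodo-3,4-bis-O-(methoxymethyl)-2-O-(4-methoxybenzyl)-α-D-glucopyranoside | CO[C@H]1O[C@H](CI)[C@@H](OCOC)[C@H](OCOC)[C@H]1OCc1ccc(OC)cc1 | intermediate
7 | (2R,3S,4R)-3,4-bis(methoxymethoxy)-2-[(4-methoxybenzyl)oxy]hex-5-enal | O=C[C@H](OCc1ccc(OC)cc1)[C@@H](OCOC)[C@H](OCOC)C=C | intermediate
8 | (4S,5S,6R)-5,6-bis(methoxymethoxy)-4-[(4-methoxybenzyl)oxy]octa-1,7-dien-3-ol, both C3 epimers | C=CC(O)[C@H](OCc1ccc(OC)cc1)[C@@H](OCOC)[C@H](OCOC)C=C | intermediate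
9 | (4R,5S,6S)-4,5-bis(methoxymethoxy)-6-[(4-methoxybenzyl)oxy]cyclohex-2-en-1-ol, both C1 epimers | OC1C=C[C@@H](OCOC)[C@H](OCOC)[C@H]1OCc1ccc(OC)cc1 | intermediate
10 | (4R,5S,6R)-4,5-bis(methoxymethoxy)-6-[(4-methoxybenzyl)oxy]cyclohex-2-en-1-one | O=C1C=C[C@@H](OCOC)[C@H](OCOC)[C@H]1OCc1ccc(OC)cc1 | intermediate
11 | (4R,5S,6R)-2-iodo-4,5-bis(methoxymethoxy)-6-[(4-methoxybenzyl)oxy]cyclohex-2-en-1-one | O=C1C(I)=C[C@@H](OCOC)[C@H](OCOC)[C@H]1OCc1ccc(OC)cc1 | intermediate
12 | (4R,5R,6R)-6-hydroxy-2-iodo-4,5-bis(methoxymethoxy)cyclohex-2-en-1-one | O=C1C(I)=C[C@@H](OCOC)[C@H](OCOC)[C@H]1O | intermediate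
13 | 1-(2,5-dihydroxy-4-methoxyphenyl)ethanone | CC(=O)c1cc(O)c(OC)cc1O | starting material
14 | ethyl 3-phenylpropanoate | CCOC(=O)CCc1ccccc1 | starting material
15 | 1-(2,5-dihydroxy-4-methoxyphenyl)-5-phenylpentane-1,3-dione | COc1cc(O)c(cc1O)C(=O)CC(=O)CCc1ccccc1 | intermediate (not isolated)
16 | 6-hydroxy-7-methoxy-2-(2-phenylethyl)-4H-chromen-4-one | COc1cc2oc(CCc3ccccc3)cc(=O)c2cc1O | intermediate
17 | (4R,5S,6S)-2-iodo-6-{[7-methoxy-4-oxo-2-(2-phenylethyl)-4H-chromen-6-yl]oxy}-4,5-bis(methoxymethoxy)cyclohex-2-en-1-one | COc1cc2oc(CCc3ccccc3)cc(=O)c2cc1O[C@@H]1C(=O)C(I)=C[C@@H](OCOC)[C@@H]1OCOC | intermediate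
18 | 4-phenyl-1-butyne | C#CCCc1ccccc1 | starting material
19 | lithium 4-phenylbut-1-yn-1-ide | [Li]C#CCCc1ccccc1 | intermediate (not isolated)
20 | 5-phenylpent-2-ynal | O=CC#CCCc1ccccc1 | intermediate
21 | (4R,5S,6S)-2-(1-hydroxy-5-phenylpent-2-yn-1-yl)-6-{[7-methoxy-4-oxo-2-(2-phenylethyl)-4H-chromen-6-yl]oxy}-4,5-bis(methoxymethoxy)cyclohex-2-en-1-one, both carbinol epimers | COc1cc2oc(CCc3ccccc3)cc(=O)c2cc1O[C@@H]1C(=O)C(C(O)C#CCCc2ccccc2)=C[C@@H](OCOC)[C@@H]1OCOC | intermediate
22 | (4R,5S,6S)-6-{[7-methoxy-4-oxo-2-(2-phenylethyl)-4H-chromen-6-yl]oxy}-4,5-bis(methoxymethoxy)-2-(5-phenylpent-2-ynoyl)cyclohex-2-en-1-one | COc1cc2oc(CCc3ccccc3)cc(=O)c2cc1O[C@@H]1C(=O)C(C(=O)C#CCCc2ccccc2)=C[C@@H](OCOC)[C@@H]1OCOC | intermediate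
23 | (3S,4R,5S,6S)-3-hydroxy-6-{[7-methoxy-4-oxo-2-(2-phenylethyl)-4H-chromen-6-yl]oxy}-4,5-bis(methoxymethoxy)-2-(5-phenylpent-2-ynoyl)cyclohexan-1-one, drawn as its ring enol | COc1cc2oc(CCc3ccccc3)cc(=O)c2cc1O[C@@H]1C(O)=C(C(=O)C#CCCc2ccccc2)[C@H](O)[C@@H](OCOC)[C@@H]1OCOC | intermediate (not isolated)
24 | (5S,6R,7S,8S)-5-hydroxy-8-{[7-methoxy-4-oxo-2-(2-phenylethyl)-4H-chromen-6-yl]oxy}-6,7-bis(methoxymethoxy)-2-(2-phenylethyl)-5,6,7,8-tetrahydro-4H-chromen-4-one | COc1cc2oc(CCc3ccccc3)cc(=O)c2cc1O[C@@H]1c2oc(CCc3ccccc3)cc(=O)c2[C@H](O)[C@@H](OCOC)[C@@H]1OCOC | intermediate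
25 | (5S,6R,7S,8S)-5,6,7-trihydroxy-8-{[7-methoxy-4-oxo-2-(2-phenylethyl)-4H-chromen-6-yl]oxy}-2-(2-phenylethyl)-5,6,7,8-tetrahydro-4H-chromen-4-one | COc1cc2oc(CCc3ccccc3)cc(=O)c2cc1O[C@@H]1c2oc(CCc3ccccc3)cc(=O)c2[C@H](O)[C@@H](O)[C@@H]1O | target

**Total step count:** 17
**Longest linear sequence:** 15 steps (steps 1–10, 12, 14–17, from 1 to 25)

**Steps most likely to fail**

1. Step 16 (the proposed cascade). Water may add to the gold-activated alkyne instead of C5 and lead to the isomeric pyranone bridged through C5. The enol may close 5-exo-dig. Water may approach C5 syn to the C6 MOM ether. Acid released from the catalyst may strip a MOM group or start aromatisation of the carbocycle. The fallback sets out from 21 and returns to the route at 23, which is then isolated and closed to 24. Nucleophilic epoxidation of the enone of 21 (t-BuOOH, DBU, CH2Cl2, 0 °C, Weitz–Scheffer type), with the peroxide attacking the enone β-carbon anti to the neighbouring MOM ether, should give the epoxy ketone F1. Reductive opening of this α,β-epoxy ketone at its α-carbon with the selenide reagent from (PhSe)2 and NaBH4 (EtOH, AcOH, 0 °C) should give the 3-hydroxy ketone diol F2, leaving the future C5–O bond intact. MnO2 (CH2Cl2, 23 °C) should then oxidise only the propargylic carbinol and give 23. The established 6-endo-dig cyclisation of enolised hydroxy ynones (p-TsOH·H2O 10 mol % or AuCl3 2 mol %, CH2Cl2, 0 °C) should convert 23 into 24. Here C5 is fixed by the epoxide before the ring closes.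

2. Step 12 (Mitsunobu etherification of the α-ketol). The basic hydrazide may epimerise C6 of substrate or product, or the activated ketol may eliminate toward an enol ether and aromatise instead of being displaced. The fallback sets out from 12 and returns at 17. The hydroxyl is converted into a sulfonate (Tf2O, pyridine, CH2Cl2, −40 °C) to give the triflate F3. This is displaced by the caesium phenoxide of 16 (Cs2CO3, MeCN, 0 °C), a two-stage Williamson-type SN2 etherification with the same inversion at C6 but without phosphine or azodicarboxylate.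

3. Step 14 (Nozaki–Hiyama–Kishi coupling of the α-iodoenone). The alkenyl metal species may be protonated (reductive loss of iodine) or the ynal may be consumed by reduction and oligomerisation before C–C bond formation. The fallback sets out from 17 and returns at 22, omitting 21 and step 15 (no new compound, F0). It is a carbonylative Sonogashira coupling of 17 with alkyne 18 (PdCl2(PPh3)2, CuI, i-Pr2NEt, CO 5 bar, THF, 23 °C), in which CO insertion into the alkenylpalladium bond precedes alkynyl transfer and the ynone is formed directly.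

**Further compounds**

F1 | step 16 | 1-(1-hydroxy-5-phenylpent-2-yn-1-yl)-3-{[7-methoxy-4-oxo-2-(2-phenylethyl)-4H-chromen-6-yl]oxy}-4,5-bis(methoxymethoxy)-7-oxabicyclo[4.1.0]heptan-2-one, oxirane oxygen trans to the C5 MOM ether, other centres as in 21 | COc1cc2oc(CCc3ccccc3)cc(=O)c2cc1O[C@@H]1C(=O)[C@]2(C(O)C#CCCc3ccccc3)O[C@@H]2[C@@H](OCOC)[C@@H]1OCOC
F2 | step 16 | (3S,4R,5S,6S)-3-hydroxy-2-(1-hydroxy-5-phenylpent-2-yn-1-yl)-6-{[7-methoxy-4-oxo-2-(2-phenylethyl)-4H-chromen-6-yl]oxy}-4,5-bis(methoxymethoxy)cyclohexan-1-one, epimer mixture at C2 and at the side-chain carbinol | COc1cc2oc(CCc3ccccc3)cc(=O)c2cc1O[C@@H]1C(=O)C(C(O)C#CCCc2ccccc2)[C@H](O)[C@@H](OCOC)[C@@H]1OCOC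
F3 | step 12 | 3-iodo-5,6-bis(methoxymethoxy)-2-oxocyclohex-3-en-1-yl trifluoromethanesulfonate, configuration as in 12 | O=C1C(I)=C[C@@H](OCOC)[C@H](OCOC)[C@H]1OS(=O)(=O)C(F)(F)F
F0 | step 14 | none | none
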